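**Assumption:** (S)-pinostrobin, (2S)-5-hydroxy-7-methoxyflavanone, is bought as the single enantiomer. The SMILES stereocentre (O[C@H](Ph)CH2) works out to 2S, the same as natural pinostrobin.

## Retrosynthetic overview
1. Target **3** is 5-hydroxy-7-methoxyflavanone carrying a 2-hydroxybenzyl group on each of C6 and C8.
2. Disconnecting both Ar–CH2Ar′ bonds is a double ortho-hydroxybenzylation. It needs a 2-hydroxybenzyl cation or ortho-quinone methide (o-QM) equivalent, which comes from salicyl alcohol **2**.
3. The remaining fragment is (S)-pinostrobin (**1**). Only C6 and C8 are free, activated positions on its phloroglucinol-type ring A.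
4. No ring is formed in the route. Rings A, B and C and the C2 (S) stereocentre are already in **1**, and the route must not disturb C2.

## Route

**Step 1**
Reactants: **1**, (S)-pinostrobin; **2**, 2-hydroxybenzyl alcohol (salicyl alcohol), about 4 equiv
Product: **3**, 7-methoxydichamanetin
Conditions: **2** (4 equiv, added in portions), TsOH·H2O (20 mol %), MeCN, 80 °C, 12–16 h
Reagents that add atoms: 2-hydroxybenzyl alcohol, OCc1ccccc1O (it supplies both 2-hydroxybenzyl groups). TsOH is only a catalyst.
Why: Acid dehydrates **2** to a transient o-QM (not isolated), which the electron-rich C6 and C8 of ring A attack in a 1,4-addition (Friedel–Crafts-type o-hydroxybenzylation), twice. The 7-OMe and 5-OH direct both benzylations to C6 and C8. No new stereocentre forms, and the non-basic conditions avoid retro-oxa-Michael ring opening, so C2 stays (S).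

## Checks
- **Structure match:** Product **3** has the 5-OH (chelated to C4=O), the 7-OMe, 2-hydroxybenzyl groups at C6 and C8, the phenyl at C2, and the intact 6-membered chromanone ring. This matches the target SMILES.
- **Atom balance:** C16H14O4 + 2 C7H8O2 − 2 H2O = C30H26O6, which is the target formula.
- **Functional groups:** The ketone, aryl methyl ether and flavanone C–O bond survive dilute acid at 80 °C.
- **Stereochemistry:** C2 is the only stereocentre. It is set by the chiral-pool starting material and is not touched in the route.

## Compound list
1 | (S)-pinostrobin, (2S)-5-hydroxy-7-methoxy-2-phenylchroman-4-one | COc1cc(O)c2c(c1)O[C@H](c1ccccc1)CC2=O | starting material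
2 | 2-hydroxybenzyl alcohol (salicyl alcohol) | OCc1ccccc1O | starting material
3 | 7-methoxydichamanetin, (2S)-5-hydroxy-7-methoxy-6,8-bis(2-hydroxybenzyl)-2-phenylchroman-4-one | COc1c(Cc2ccccc2O)c(O)c2c(c1Cc1ccccc1O)O[C@H](c1ccccc1)CC2=O | target

## Summary
Total step count: 1. Longest linear sequence: 1 step (from **1**).

**Three steps or issues most likely to fail**
1. **Over-alkylation or oligomerisation (the single step).** Salicyl alcohol can self-condense, and the pendant phenol rings can also be benzylated.
   - Fallback: a different approach. Brominate or iodinate pinostrobin at C6 and C8 (NIS or NBS), then do a double Suzuki–Miyaura coupling with potassium 2-(benzyloxy)benzyltrifluoroborate (Pd cat.), then remove the benzyl groups by H2, Pd/C.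
2. **Partial racemisation at C2.** Acid and heat could open the ring to the 2′-hydroxychalcone and re-close it.
   - Fallback: a different approach. Benzylate the achiral 2′,6′-dihydroxy-4′-methoxyacetophenone at C3 and C5, condense with benzaldehyde (Claisen–Schmidt) to the chalcone, and close the ring by enantioselective intramolecular oxa-Michael addition with a bifunctional cinchona-thiourea or iminophosphorane catalyst.
3. **Incomplete bis-benzylation, leaving inseparable 6- and 8-mono products.** The second benzylation is sterically and electronically slower.
   - Fallback: a different electrophile. Use 2-(benzyloxy)benzyl alcohol with a Lewis acid (Sc(OTf)3) for a cleaner cation alkylation, then remove the benzyl ethers by mild hydrogenolysis (H2, Pd/C, EtOAc). This makes a 2-step route.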